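The numbers in the tables are simulated with made-up constants; scatter was added.

Two constants could be read from the earlier runs, and I worked them out in a note for whoever took over the bench.

| flask | starting material | coupling partner | remark | time |
|---|---|---|---|---|
| alpha | 0.40 M | 0.12 M | run made earlier |  |
| theta | 0.40 M | 0.18 M | run made earlier |  |
| flask | 0.40 M | 0.240 M |  | 15 d |

| run | time / d | product / % | intermediate / % |
|---|---|---|---|
| alpha | 3.00 | 17.0 | 7.4 |
| alpha | 6.00 | 18.0 | 6.9 |
| alpha | 10.0 | 18.5 | 7.1 |
| alpha | 12.0 | 18.1 | 6.6 |
| theta | 1.67 | 20.1 | 13.5 |
| theta | 4.00 | 25.5 | 10.2 |
| theta | 8.00 | 26.2 | 10.2 |
| theta | 12.0 | 26.2 | 10.0 |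

(readings scatter by 0.3 percentage points)

- what was read earlier has a scatter of 0.3 percentage points, one standard deviation
- on the list of suspects stand: starting material + coupling partner <-> intermediate; intermediate <-> product
- the reaction counts as stopped when no species that holds the starting material changes by six tenths of a point or more over the second half of the time

* at 15 d, what has stopped the reaction, if anything has (the coupling partner has run out first / it is still moving / all of the starting material has reacted / forward and back rates have come level)
* product at 15 d, in percent of the starting material charged
* intermediate at 15 d, in percent of the starting material charged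

The theta run's last reading had 0.145 M of coupling partner bound and 0.0352 M still free, although its product read 26.2 % at 8.00 d and 26.2 % at 12.0 d. That run had therefore come to rest with partner in hand. From it I took the holding constant, c(intermediate) plus c(product) over c(starting material) times c(coupling partner), which is the overall equilibrium constant: 16.1 M⁻¹. The alpha run's last reading gave 15.5 M⁻¹, and theta's ratio of product to intermediate read 2.62.

For the flask, with 0.240 M of partner, I solved the constant and got 0.186 M bound. So I told my successor to expect 33.7 % product, 12.8 % intermediate and 0.0540 M of partner free at 15 d. Theta's product had stood flat from 8.00 d, so I saw no gain in waiting past 15 d, and I asked that no fresh partner go in, since my balance was reckoned for this charge.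

The forecast, reckoned apart from mine, said forward and back rates have come level, with 33.9 % product and 13 % intermediate, since what stayed in the runs “points to equilibrium”.

The flask gave forward and back rates have come level, with 33.9 % product and 12.5 % intermediate.

    starting material + coupling partner ⇌ intermediate (K = 4.30 M⁻¹, k = 2.47 M⁻¹ h⁻¹)
    intermediate ⇌ product (K = 2.70, k = 0.0385 h⁻¹)

The flask's own figures gave a holding constant of 15.9 M⁻¹. Conversion of starting material in the flask stopped at 46.4 % mainly through the using up of coupling partner: the same flask with partner kept at its charge reached 79.2 %. With 0.096 M of partner in a neighbouring flask, the constant gave 16.3 % of that charge free, and that flask held 16 %.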